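Count what is missing.

| flask | starting material | protic impurity | capture agent | remark | time |
|---|---|---|---|---|---|
| east | 1 M | 0.25 M | 0.020 M | run made earlier |  |
| north | 1 M | 0.38 M | 0.020 M | run made earlier |  |
| north-west | 0.50 M | 0.50 M | 0.020 M | run made earlier |  |
| midnight | 1.0 M | 0.500 M | 0.0200 M |  | 50 h |
| winter | 1.0 M | 0.500 M | 0.0200 M |  | 30 h |
| summer | 1.0 M | 0.500 M | 0.0200 M |  | 20 h |

| run | time / h | starting material / % | target / % | intermediate A / % | side product / % | trapped intermediate / % |
|---|---|---|---|---|---|---|
| east | 1.50 | 85 | 0 | 7 | 8 | 0 |
| east | 4.00 | 58 | 2 | 8 | 27 | 0 |
| east | 8.00 | 38 | 1 | 2 | 42 | 0 |
| east | 20.0 | 12 | 0 | 2 | 74 | 3 |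
| north | 2.50 | 71 | 2 | 7 | 16 | 0 |
| north | 8.00 | 32 | 3 | 1 | 45 | 0 |
| north | 12.0 | 24 | 0 | 3 | 55 | 0 |
| north | 20.0 | 8 | 0 | 1 | 67 | 1 |
| north-west | 1.50 | 79 | 2 | 0 | 6 | 0 |
| north-west | 4.00 | 52 | 1 | 7 | 23 | 0 |
| north-west | 8.00 | 25 | 0 | 3 | 39 | 0 |
| north-west | 20.0 | 6 | 0 | 0 | 62 | 0 |

(scatter of a reading: 2 percentage points)

1. which of these there is most of at the end, counted by the starting material in it, midnight (trapped intermediate / target / side product / intermediate A / starting material)
2. which of these there is most of at the end, counted by the starting material in it, winter (trapped intermediate / target / side product / intermediate A / starting material)
3. which of these there is most of at the end, counted by the starting material in it, summer (trapped intermediate / target / side product / intermediate A / starting material)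
4. final amount of the leader among these, as a percentage of the starting material charged, in midnight
5. final amount of the leader among these, as a percentage of the starting material charged, in winter
6. final amount of the leader among these, as a percentage of the starting material charged, in summer

- what was read earlier has a scatter of 2 percentage points, one standard deviation

At the last reading the percentages add up short by 9.00% in the east run, 23.0% in the north run and 32.0% in the north-west run. From the east run to the north run the charges of starting material and capture agent stay the same while the impurity charge rises from 0.25 M to 0.38 M, and the shortfall is larger in the north run, so starting material seems to have a second, unseen exit. My own reckoning assumes that this exit takes one protic impurity per starting material, and it uses the north-west run, whose shortfall is larger than the other two and so stands clearest of the scatter.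

Define the bias, a selectivity factor, as the rate of unseen loss over the rate of forming side product, per unit of [protic impurity]. The comparison therefore drifts towards side product as impurity is consumed. The bias is then the logarithm of the fall in [protic impurity], divided by the [side product] formed. In the north-west run the shortfall at the last reading comes to 0.160 M, which on that assumption takes impurity from 0.50 M to 0.340 M, while the same reading shows 0.310 M of side product, so the bias read there, with the scatter of those readings, is 1.24 M⁻¹.

For the new flasks, the first link holds impurity at 0.500 M. The loss then runs at 0.622 of the side-product rate, which gives side product an estimated 61.7% of the charge once the starting material has reacted. This link is weak, since that share would consume 0.383 M of impurity. Letting impurity fall along the bias gives 73.2%, which overshoots. Starting again from the mean of the two, 67.4%, gives 71.6%, the figure I commit to for midnight.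

The north-west run read 6% starting material at 20.0 h. Taking that decay over, although the north-west run was charged with 0.50 M of starting material and these flasks with 1.0 M, and subtracting what remains gives 70.1% for winter and 65.6% for summer, with side product leading in my estimate.

The forecast names side product, side product and side product as leaders, with 70%, 67% and 62%, each lower than my figure for the same flask, holding that “a growing share goes somewhere unseen”.

The flasks give side product at 67.7%, side product at 66.2% and side product at 62.0%.

    starting material ⇌ intermediate A (K = 7.00, k = 0.100 h⁻¹)
    intermediate A → target (k = 0.00930 h⁻¹)
    intermediate A → side product (k = 1.30 h⁻¹)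
    intermediate A ⇌ intermediate B (K = 0.240, k = 0.0270 h⁻¹)
    starting material + protic impurity → quenched substrate (k = 0.140 M⁻¹ h⁻¹)
    capture agent + intermediate A → trapped intermediate (k = 0.550 M⁻¹ h⁻¹)

In midnight, quenching runs at 0.700 of the forward step to intermediate A at the start. By 50.0 h that ratio is 0.265, with protic impurity at 38% of its charge and quenched substrate at 31.1%. Applied to midnight's side product, the bias gives 43.2% of the impurity charge left, and the flask holds 38%. A further flask, like winter but with 1.2 M of impurity, ends with 43.3% of side product, from which the bias gives 58.5% of its impurity charge left, and that flask holds 54%.

The numbers in the tables come from a simulation with made-up constants.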